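Think of late times first: partner, charged at 0.0840 M against 0.280 M of the two substrates, also decays by itself with a half-life of 12.8 s, so the end of this flask is a matter of partner, and the early moment asked about is a matter of where the catalyst sits.

    free catalyst + left-handed substrate ⇌ catalyst intermediate A (K1 = 11 L mol⁻¹, k1 = 6500 L mol⁻¹ s⁻¹)
    free catalyst + right-handed substrate ⇌ catalyst intermediate B (K2 = 160 L mol⁻¹, k2 = 2000 L mol⁻¹ s⁻¹)
    partner + catalyst intermediate A → free catalyst + left-handed product (k3 = 3300 L mol⁻¹ s⁻¹)
    partner + catalyst intermediate B → free catalyst + right-handed product (k4 = 400 L mol⁻¹ s⁻¹)
    free catalyst + impurity → spent catalyst (k5 = 41000 L mol⁻¹ s⁻¹)
    partner → decomposed reagent (k6 = 0.054 s⁻¹)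

left-handed substrate 0.14 M; partner 0.600 equiv; free catalyst 0.16 mol%; impurity 41 µM; right-handed substrate 0.14 M

* the form that holds most of the catalyst when 5.0 % of the left-handed substrate and right-handed substrate together are converted (catalyst intermediate A / spent catalyst / catalyst intermediate B / free catalyst)
* its share of the catalyst then
* apparent order in partner when 5.0 % of the left-handed substrate and right-handed substrate together are converted (percent change of the rate of making left-handed product for one percent more partner charged)
* apparent order in free catalyst when 5.0 % of the left-handed substrate and right-handed substrate together are converted (percent change of the rate of making left-handed product for one percent more free catalyst charged)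

You can place the catalyst with two numbers. Each intermediate stands beside free catalyst as capture over leaving: how fast free catalyst takes the substrate, over how fast the intermediate falls back and goes on with partner, the two ways out together. I take both at the charge, as a steady state.

| form | capture | leaving | holding number |
|---|---|---|---|
| catalyst intermediate A | 910 s⁻¹ | 868 s⁻¹ | 1.05 |
| catalyst intermediate B | 280 s⁻¹ | 46.1 s⁻¹ | 6.07 |

Intermediate A forms faster than B, but it also leaves far faster than B. Their quotient, 5.79, is the holding ratio, intermediate B standing per intermediate A; a catalyst treating mirror images alike would give 1.

Each active catalyst then turns over at 60.9 s⁻¹, so 224 µM of catalyst reaches the mark in about 1.03 s. Meanwhile impurity has taken 12.6 % of the catalyst. My resting state is therefore catalyst intermediate B, with 65.4 %.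

More catalyst meets the same impurity, giving an order of 1.14. My local order in partner is 1.27: partner stands in the rate of making left-handed product, and it also takes catalyst out of the intermediates. At a set conversion I take the partner consumed by turnover as the same, which raises this to 1.52.

The forecast gave catalyst intermediate B at 67 % (62 % to 72 %) and orders of 1.7 and 1.26, both higher than mine, saying “Treating the intermediates as steady state, B dominates.”

The flask reaches the mark at 1.27 s, later than my time, with catalyst intermediate B at 67.0 % and orders of 1.7 and 1.3; intermediate B per intermediate A is then 6.54. Part of what holds the rate down is the path between free catalyst and intermediate B. Removing that path removes 5.79 times A's holding number from the catalyst's balance, which reckons a gain of 3.97. The run without that path makes left-handed product at 4.26 times the actual rate. That path is also the largest single effect on the order in partner, which falls in that run from 1.7 to 1.1, lower than the 1.4 of the run without the step from partner and intermediate B.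

(The constants are those of an exercise; the result is computed.)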